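**Retrosynthetic overview** (flavanone half unprimed, rings A, B, C; flavone half double-primed, rings A'', B'', C'')
- The plan rests on ring C: C2 is a CH bound to O1 and to the 4-oxygenated ring B, so it is the benzylic carbon of a 4-alkoxybenzyl ether of a ring A oxygen, and C3 lies between the C4 carbonyl and C3'' of the flavone. Ring C is therefore cut at C2–C3 (carbene at C3, benzylic C–H at C2).
- The diazoketone comes from the CH2 ketone by diazo transfer. That ketone is cut at the C3–C3'' bond into a ring A acetophenone and a 3-iodoflavone, joined by palladium-catalysed α-arylation with all phenols already protected.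
- The ring A acetophenone carries two identical ortho 4-(benzyloxy)benzyl ethers (either one delivers C2 and ring B, the other protects O5) and a para benzyl ether. They are put on 2,4,6-trihydroxyacetophenone one at a time, in the order set by acidity and chelation.
- The iodoflavone comes from a benzylated 2-hydroxyacetophenone and 4-(benzyloxy)benzoyl chloride (Baker–Venkataraman), then lithiation and iodination at C3''.
- Ring order: C'' (step 1), then ring C (step 8). C2 is set by the catalyst, C3 by equilibration, and hydrogenolysis then frees the six phenols.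

Key step: step 8

Assumption: the sense of induction of Rh2(PTTL)4 at C2 cannot be derived with certainty for this carbene, so the enantiomer that gives the 2S series, as judged from the first run, is used; the 2,3-trans isomer is taken to be the more stable one, and 1-[2,4-bis(benzyloxy)-6-hydroxyphenyl]ethanone (1) is taken to be a catalogue compound.

**Step 1**
Reactants: 1 1-[2,4-bis(benzyloxy)-6-hydroxyphenyl]ethanone; 2 4-(benzyloxy)benzoyl chloride
Product: 4 5,7-bis(benzyloxy)-2-[4-(benzyloxy)phenyl]-4H-chromen-4-one, via 1,3-diketone 3 (not isolated)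
Conditions: LiN(SiMe3)2 (3.2 equiv), THF, −78 → −10 °C; 2 (1.05 equiv), −78 °C → rt; 1 M HCl; then NaOAc, AcOH, 100 °C
Reagents that add atoms: none
Why: In this Baker–Venkataraman-type flavone synthesis the lithium dianion of 1 is aroylated at the enolate carbon, and the 2-hydroxyaryl 1,3-diketone then cyclodehydrates in buffered acetic acid to ring C'', conditions that leave the three benzyl ethers intact.

**Step 2**
Reactants: 4 5,7-bis(benzyloxy)-2-[4-(benzyloxy)phenyl]-4H-chromen-4-one
Product: 5 5,7-bis(benzyloxy)-2-[4-(benzyloxy)phenyl]-3-iodo-4H-chromen-4-one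
Conditions: LiN(iPr)2 (1.3 equiv), THF, −78 °C; I2 (1.5 equiv), THF, −78 °C → rt; aq. Na2S2O3
Reagents that add atoms: iodine, II
Why: Lithiation of a flavone at C3'' by a hindered lithium amide (the C4'' carbonyl holds the lithium) followed by iodinolysis is regiospecific, whereas electrophilic iodination would attack C6'' or C8'' of the electron-rich ring A''.

**Step 3**
Reactants: 6 1-(2,4,6-trihydroxyphenyl)ethanone; 7 benzyl bromide
Product: 8 1-[4-(benzyloxy)-2,6-dihydroxyphenyl]ethanone
Conditions: 7 (1.0 equiv), K2CO3 (1.05 equiv), DMF, 0 °C → rt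
Reagents that add atoms: none
Why: Williamson etherification with one equivalent of base and halide should go mainly to the para hydroxyl, which is the most acidic (vinylogous acid of the acetyl group) and the only one neither hindered nor hydrogen-bonded; the dibenzyl by-product is removed by chromatography.

**Step 4**
Reactants: 8 1-[4-(benzyloxy)-2,6-dihydroxyphenyl]ethanone; 9 4-(benzyloxy)benzyl chloride
Product: 10 1-{4-(benzyloxy)-2-[4-(benzyloxy)benzyloxy]-6-hydroxyphenyl}ethanone
Conditions: 9 (1.05 equiv), K2CO3 (1.2 equiv), KI (cat.), acetone, reflux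
Reagents that add atoms: none
Why: Williamson etherification of one of the two equivalent ortho hydroxyls should stop at the mono-ether, because the remaining hydroxyl is locked in a hydrogen bond to the carbonyl and is inert under these mild conditions.

**Step 5**
Reactants: 10 1-{4-(benzyloxy)-2-[4-(benzyloxy)benzyloxy]-6-hydroxyphenyl}ethanone; 9 4-(benzyloxy)benzyl chloride
Product: 11 1-{4-(benzyloxy)-2,6-bis[4-(benzyloxy)benzyloxy]phenyl}ethanone
Conditions: 9 (1.3 equiv), Cs2CO3 (1.5 equiv), Bu4NI (cat.), DMF, 60 °C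
Reagents that add atoms: none
Why: The chelated hydroxyl needs forcing Williamson conditions; the caesium phenoxide in DMF breaks the hydrogen bond and is alkylated, while carbonate does not alkylate the acetyl group.

**Step 6**
Reactants: 11 1-{4-(benzyloxy)-2,6-bis[4-(benzyloxy)benzyloxy]phenyl}ethanone; 5 5,7-bis(benzyloxy)-2-[4-(benzyloxy)phenyl]-3-iodo-4H-chromen-4-one
Product: 12 5,7-bis(benzyloxy)-2-[4-(benzyloxy)phenyl]-3-(2-{4-(benzyloxy)-2,6-bis[4-(benzyloxy)benzyloxy]phenyl}-2-oxoethyl)-4H-chromen-4-one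
Conditions: Pd2(dba)3 (2.5 mol%), Xantphos (6 mol%), K3PO4 (3 equiv), toluene, 90 °C
Reagents that add atoms: none
Why: In this palladium-catalysed α-arylation of a ketone (Buchwald–Hartwig type) the C3''–I bond adds to zerovalent palladium, iodide is exchanged for the potassium enolate of the methyl ketone, and reductive elimination from the wide-bite-angle Xantphos complex forms the C3–C3'' bond; the more acidic product rests as its enolate, which prevents a second arylation.

**Step 7**
Reactants: 12 5,7-bis(benzyloxy)-2-[4-(benzyloxy)phenyl]-3-(2-{4-(benzyloxy)-2,6-bis[4-(benzyloxy)benzyloxy]phenyl}-2-oxoethyl)-4H-chromen-4-one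
Product: 13 5,7-bis(benzyloxy)-2-[4-(benzyloxy)phenyl]-3-(2-{4-(benzyloxy)-2,6-bis[4-(benzyloxy)benzyloxy]phenyl}-1-diazo-2-oxoethyl)-4H-chromen-4-one
Conditions: 4-acetamidobenzenesulfonyl azide (1.5 equiv), DBU (1.5 equiv), MeCN/CH2Cl2, 0 °C → rt, dark
Reagents that add atoms: 4-acetamidobenzenesulfonyl azide, CC(=O)Nc1ccc(cc1)S(=O)(=O)N=[N+]=[N-]
Why: In this Regitz diazo transfer DBU forms the enolate of the benzyl-type ketone (as with deoxybenzoins), which attacks the terminal azide nitrogen and expels the sulfonamide.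

**Step 8**
Reactants: 13 5,7-bis(benzyloxy)-2-[4-(benzyloxy)phenyl]-3-(2-{4-(benzyloxy)-2,6-bis[4-(benzyloxy)benzyloxy]phenyl}-1-diazo-2-oxoethyl)-4H-chromen-4-one
Product: 15 (2S,3R)-7-(benzyloxy)-5-[4-(benzyloxy)benzyloxy]-2-[4-(benzyloxy)phenyl]-3-{5,7-bis(benzyloxy)-2-[4-(benzyloxy)phenyl]-4-oxo-4H-chromen-3-yl}chroman-4-one, via cis-chromanone 14 (not isolated)
Conditions: Rh2(PTTL)4 (2 mol%, enantiomer chosen for the 2S chromanone), 4 Å MS, toluene, slow addition of 13, −40 °C → rt; then SiO2, CH2Cl2, rt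
Reagents that add atoms: none
Why: Rh2(PTTL)4, dirhodium tetrakis(N-phthaloyl-tert-leucinate), a chiral carboxylate of divalent rhodium, expels N2 from 13, and the carbene at C3 (aroyl acceptor, chromen-3-yl donor) takes a benzylic hydrogen of one ortho OCH2Ar group through a three-centre, hydride-shift-like transition state, forming C2–C3 with retention at C2. The closest known reaction is the intramolecular C–H insertion of 2-alkoxyaryl alpha-diazoketones into the ether alpha-C–H bond under chiral dirhodium carboxylates, which gives chroman-4-ones; the alkenyl-type donor on the carbene is the only extension. Ring C closes as a six-membered ring by 1,6-insertion, since the 1,5-position is the ether oxygen and every other benzylic C–H bond of the molecule (para ether of ring A, ethers of the flavone) would need a ring of seven or more atoms. C2 is set by the chiral ligand pocket, which chooses one of the two enantiotopic benzylic hydrogens (the two ortho ethers are interchanged by rotation about the aryl–carbonyl bond, so both give the same product), whereas C3 is set afterwards by equilibration of the kinetic cis isomer 14 through its enol on silica, which places the flavonyl group trans to ring B (2S,3R). The step needs insertion to win over oxonium ylide formation with 1,2-shift of the benzyl group and over attack on the ortho carbons of ring B''. Working for insertion are the double activation of the C–H bond (alpha to oxygen and 4-alkoxybenzylic), the low basicity of an aryl ether oxygen on an acylated arene, the tempered electrophilicity of a donor/acceptor carbene under bulky ligands, and the meta relation of the ring B'' ortho carbons to the benzyloxy group.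

**Step 9**
Reactants: 15 (2S,3R)-7-(benzyloxy)-5-[4-(benzyloxy)benzyloxy]-2-[4-(benzyloxy)phenyl]-3-{5,7-bis(benzyloxy)-2-[4-(benzyloxy)phenyl]-4-oxo-4H-chromen-3-yl}chroman-4-one
Product: 16 (2S,3R)-5,7-dihydroxy-2-(4-hydroxyphenyl)-3-[5,7-dihydroxy-2-(4-hydroxyphenyl)-4-oxo-4H-chromen-3-yl]chroman-4-one
Conditions: H2 (1 atm), 10% Pd/C, THF/EtOAc, rt
Reagents that add atoms: none
Why: Hydrogenolysis should cleave the six O-benzyl bonds and the primary aryl O–CH2 bond of the 4-oxybenzyl linker on O5 much faster than the secondary, ring-bound C2–O1 bond, and the neutral medium leaves C2 and C3 untouched.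

**Compound list**
1 | 1-[2,4-bis(benzyloxy)-6-hydroxyphenyl]ethanone | CC(=O)c1c(O)cc(OCc2ccccc2)cc1OCc1ccccc1 | starting material
2 | 4-(benzyloxy)benzoyl chloride | O=C(Cl)c1ccc(OCc2ccccc2)cc1 | starting material
3 | 1-[2,4-bis(benzyloxy)-6-hydroxyphenyl]-3-[4-(benzyloxy)phenyl]propane-1,3-dione (1,3-diketone) | O=C(CC(=O)c1ccc(OCc2ccccc2)cc1)c1c(O)cc(OCc2ccccc2)cc1OCc1ccccc1 | intermediate
4 | 5,7-bis(benzyloxy)-2-[4-(benzyloxy)phenyl]-4H-chromen-4-one | O=c1cc(-c2ccc(OCc3ccccc3)cc2)oc2cc(OCc3ccccc3)cc(OCc3ccccc3)c12 | intermediate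
5 | 5,7-bis(benzyloxy)-2-[4-(benzyloxy)phenyl]-3-iodo-4H-chromen-4-one | O=c1c(I)c(-c2ccc(OCc3ccccc3)cc2)oc2cc(OCc3ccccc3)cc(OCc3ccccc3)c12 | intermediate
6 | 1-(2,4,6-trihydroxyphenyl)ethanone | CC(=O)c1c(O)cc(O)cc1O | starting material
7 | benzyl bromide | BrCc1ccccc1 | starting material
8 | 1-[4-(benzyloxy)-2,6-dihydroxyphenyl]ethanone | CC(=O)c1c(O)cc(OCc2ccccc2)cc1O | intermediate
9 | 4-(benzyloxy)benzyl chloride | ClCc1ccc(OCc2ccccc2)cc1 | starting material
10 | 1-{4-(benzyloxy)-2-[4-(benzyloxy)benzyloxy]-6-hydroxyphenyl}ethanone | CC(=O)c1c(O)cc(OCc2ccccc2)cc1OCc1ccc(OCc2ccccc2)cc1 | intermediate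
11 | 1-{4-(benzyloxy)-2,6-bis[4-(benzyloxy)benzyloxy]phenyl}ethanone | CC(=O)c1c(OCc2ccc(OCc3ccccc3)cc2)cc(OCc2ccccc2)cc1OCc1ccc(OCc2ccccc2)cc1 | intermediate
12 | 5,7-bis(benzyloxy)-2-[4-(benzyloxy)phenyl]-3-(2-{4-(benzyloxy)-2,6-bis[4-(benzyloxy)benzyloxy]phenyl}-2-oxoethyl)-4H-chromen-4-one | O=C(Cc1c(-c2ccc(OCc3ccccc3)cc2)oc2cc(OCc3ccccc3)cc(OCc3ccccc3)c2c1=O)c1c(OCc2ccc(OCc3ccccc3)cc2)cc(OCc2ccccc2)cc1OCc1ccc(OCc2ccccc2)cc1 | intermediate
13 | 5,7-bis(benzyloxy)-2-[4-(benzyloxy)phenyl]-3-(2-{4-(benzyloxy)-2,6-bis[4-(benzyloxy)benzyloxy]phenyl}-1-diazo-2-oxoethyl)-4H-chromen-4-one | [N-]=[N+]=C(C(=O)c1c(OCc2ccc(OCc3ccccc3)cc2)cc(OCc2ccccc2)cc1OCc1ccc(OCc2ccccc2)cc1)c1c(-c2ccc(OCc3ccccc3)cc2)oc2cc(OCc3ccccc3)cc(OCc3ccccc3)c2c1=O | intermediate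
14 | (2S,3S)-7-(benzyloxy)-5-[4-(benzyloxy)benzyloxy]-2-[4-(benzyloxy)phenyl]-3-{5,7-bis(benzyloxy)-2-[4-(benzyloxy)phenyl]-4-oxo-4H-chromen-3-yl}chroman-4-one (cis) | O=C1c2c(OCc3ccc(OCc4ccccc4)cc3)cc(OCc3ccccc3)cc2O[C@H](c2ccc(OCc3ccccc3)cc2)[C@@H]1c1c(-c2ccc(OCc3ccccc3)cc2)oc2cc(OCc3ccccc3)cc(OCc3ccccc3)c2c1=O | intermediate
15 | (2S,3R)-7-(benzyloxy)-5-[4-(benzyloxy)benzyloxy]-2-[4-(benzyloxy)phenyl]-3-{5,7-bis(benzyloxy)-2-[4-(benzyloxy)phenyl]-4-oxo-4H-chromen-3-yl}chroman-4-one (trans) | O=C1c2c(OCc3ccc(OCc4ccccc4)cc3)cc(OCc3ccccc3)cc2O[C@H](c2ccc(OCc3ccccc3)cc2)[C@H]1c1c(-c2ccc(OCc3ccccc3)cc2)oc2cc(OCc3ccccc3)cc(OCc3ccccc3)c2c1=O | intermediate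
16 | (2S,3R)-5,7-dihydroxy-2-(4-hydroxyphenyl)-3-[5,7-dihydroxy-2-(4-hydroxyphenyl)-4-oxo-4H-chromen-3-yl]chroman-4-one | O=C1c2c(O)cc(O)cc2O[C@H](c2ccc(O)cc2)[C@H]1c1c(-c2ccc(O)cc2)oc2cc(O)cc(O)c2c1=O | target

**Totals**
Total step count: 9. Longest linear sequence: 7 steps (6 to 16 through steps 3 to 9); the iodoflavone branch (steps 1 and 2) joins at step 6.

**Steps most likely to fail**

Step 8. The carbene may be diverted to an oxonium ylide at the ortho ether oxygen, followed by 1,2-shift of the 4-(benzyloxy)benzyl group to a benzofuran-3-one skeleton, or the catalyst may discriminate poorly between the two enantiotopic benzylic hydrogens. The fallback sets out from 12 and comes back at 16. Trifluoroacetic acid (5% v/v) with anisole (COc1ccccc1) in CH2Cl2 at 0 °C removes only the two acid-labile 4-(benzyloxy)benzyl ethers of ring A and gives the 2,6-dihydroxy ketone F1. Condensation of F1 with 4-(benzyloxy)benzaldehyde (O=Cc1ccc(OCc2ccccc2)cc1; piperidine, EtOH, reflux) closes ring C by Knoevenagel condensation and oxa-Michael addition under thermodynamic control and should give the racemic trans-chromanone F2. The (2S,3R) enantiomer F3 is separated by preparative HPLC on a chiral stationary phase and hydrogenolysed (H2, Pd/C, THF/EtOAc) to 16.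

Step 6. The potassium enolate of 11, or the enolate of the product, may add to C2'' and open the pyranone ring faster than the palladium cycle turns over, and hydrodeiodination of 5 may compete. The fallback sets out from 11 and comes back at 12; it forms the C3–C3'' bond by alkylation before ring C'' exists and uses no palladium. Ketone 11 is converted with LiN(SiMe3)2 and chlorotrimethylsilane (C[Si](C)(C)Cl; THF, −78 °C) into the trimethylsilyl enol ether F4. N-Bromosuccinimide (O=C1CCC(=O)N1Br; THF, −78 → 0 °C) brominates F4 at the terminal carbon, without attack on the electron-rich ring A, to give the α-bromoketone F5. Diketone 3, isolated from step 1 by leaving out the NaOAc/AcOH stage, is alkylated at its central carbon by F5 (K2CO3, acetone, rt) to the triketone F6. Pyridinium 4-toluenesulfonate (cat., toluene, 80 °C) then closes ring C'' by attack of the ortho hydroxyl on the 4-(benzyloxy)benzoyl carbonyl and loss of water, which should give 12.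

Step 7. Proton removal from the crowded methylene by DBU may be too slow for the azide transfer to compete with decay of the reagent, and long exposure to base may open the pyranone ring or destroy the diazoketone. The fallback sets out from 12 and comes back at 13 by deacylative diazo transfer. The lithium enolate of 12 (LiN(SiMe3)2, THF, −78 °C) is acylated with 2,2,2-trifluoroethyl trifluoroacetate (FC(F)(F)COC(=O)C(F)(F)F) and quenched with 1 M HCl to give the alpha-trifluoroacetyl ketone F7. This activated 1,3-diketone reacts with methanesulfonyl azide (CS(=O)(=O)N=[N+]=[N-]; Et3N, H2O, MeCN, rt) with loss of the trifluoroacetyl group and should give 13.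

**Further compounds**
F1 | step 8 | 5,7-bis(benzyloxy)-2-[4-(benzyloxy)phenyl]-3-{2-[4-(benzyloxy)-2,6-dihydroxyphenyl]-2-oxoethyl}-4H-chromen-4-one | O=C(Cc1c(-c2ccc(OCc3ccccc3)cc2)oc2cc(OCc3ccccc3)cc(OCc3ccccc3)c2c1=O)c1c(O)cc(OCc2ccccc2)cc1O
F2 | step 8 | racemic trans-7-(benzyloxy)-2-[4-(benzyloxy)phenyl]-3-{5,7-bis(benzyloxy)-2-[4-(benzyloxy)phenyl]-4-oxo-4H-chromen-3-yl}-5-hydroxychroman-4-one (both enantiomers) | O=C1c2c(O)cc(OCc3ccccc3)cc2O[C@H](c2ccc(OCc3ccccc3)cc2)[C@H]1c1c(-c2ccc(OCc3ccccc3)cc2)oc2cc(OCc3ccccc3)cc(OCc3ccccc3)c2c1=O.O=C1c2c(O)cc(OCc3ccccc3)cc2O[C@@H](c2ccc(OCc3ccccc3)cc2)[C@@H]1c1c(-c2ccc(OCc3ccccc3)cc2)oc2cc(OCc3ccccc3)cc(OCc3ccccc3)c2c1=O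
F3 | step 8 | (2S,3R)-7-(benzyloxy)-2-[4-(benzyloxy)phenyl]-3-{5,7-bis(benzyloxy)-2-[4-(benzyloxy)phenyl]-4-oxo-4H-chromen-3-yl}-5-hydroxychroman-4-one | O=C1c2c(O)cc(OCc3ccccc3)cc2O[C@H](c2ccc(OCc3ccccc3)cc2)[C@H]1c1c(-c2ccc(OCc3ccccc3)cc2)oc2cc(OCc3ccccc3)cc(OCc3ccccc3)c2c1=O
F4 | step 6 | {1-[4-(benzyloxy)-2,6-bis[4-(benzyloxy)benzyloxy]phenyl]ethenyloxy}trimethylsilane | C=C(O[Si](C)(C)C)c1c(OCc2ccc(OCc3ccccc3)cc2)cc(OCc2ccccc2)cc1OCc1ccc(OCc2ccccc2)cc1
F5 | step 6 | 1-{4-(benzyloxy)-2,6-bis[4-(benzyloxy)benzyloxy]phenyl}-2-bromoethanone | BrCC(=O)c1c(OCc2ccc(OCc3ccccc3)cc2)cc(OCc2ccccc2)cc1OCc1ccc(OCc2ccccc2)cc1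
F6 | step 6 | 1-[2,4-bis(benzyloxy)-6-hydroxyphenyl]-2-(2-{4-(benzyloxy)-2,6-bis[4-(benzyloxy)benzyloxy]phenyl}-2-oxoethyl)-3-[4-(benzyloxy)phenyl]propane-1,3-dione | O=C(CC(C(=O)c1ccc(OCc2ccccc2)cc1)C(=O)c1c(O)cc(OCc2ccccc2)cc1OCc1ccccc1)c1c(OCc2ccc(OCc3ccccc3)cc2)cc(OCc2ccccc2)cc1OCc1ccc(OCc2ccccc2)cc1
F7 | step 7 | 5,7-bis(benzyloxy)-2-[4-(benzyloxy)phenyl]-3-(1-{4-(benzyloxy)-2,6-bis[4-(benzyloxy)benzyloxy]phenyl}-4,4,4-trifluoro-1,3-dioxobutan-2-yl)-4H-chromen-4-one | O=C(C(C(=O)C(F)(F)F)c1c(-c2ccc(OCc3ccccc3)cc2)oc2cc(OCc3ccccc3)cc(OCc3ccccc3)c2c1=O)c1c(OCc2ccc(OCc3ccccc3)cc2)cc(OCc2ccccc2)cc1OCc1ccc(OCc2ccccc2)cc1
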